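Temperature and time were what I had to weigh for three flasks of substrate: one kept cold, one kept warm, and one warmed late.

| setting | dusk | autumn | east | south-west | west |
|---|---|---|---|---|---|
| substrate | 0.42 M | 0.66 M | 0.30 M | 0.30 M | 0.30 M |
| temperature | −20 °C | −8 °C | −15 °C |  | 0 °C |
| remark | run made earlier | run made earlier |  | at −15 °C until 40 min, from then on at 0 °C |  |
| time |  |  | 1.0 h | 1.0 h | 1.0 h |

| run | time / min | ring / % | substrate / % |
|---|---|---|---|
| dusk | 5.00 | 2.6 | 96.5 |
| dusk | 15.0 | 6.6 | 89.8 |
| dusk | 30.0 | 13.3 | 82.5 |
| dusk | 40.0 | 17.6 | 77.2 |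
| dusk | 60.0 | 23.4 | 67.9 |
| autumn | 12.0 | 31.1 | 59.5 |
| autumn | 25.0 | 49.2 | 36.2 |
| autumn | 40.0 | 58.8 | 20.4 |
| autumn | 50.0 | 60.9 | 14.0 |
| autumn | 60.0 | 61.4 | 10.0 |

(scatter of a reading: 0.3 percentage points)

- the best flask by amount of ring, in percent of the substrate charged; "all alike" if 1.5 percentage points covers them all (east / south-west / west / all alike)
- amount of ring at the end, in percent of the substrate charged, east
- amount of ring at the end, in percent of the substrate charged, south-west
- amount of ring at the end, in percent of the substrate charged, west



First, where does ring stop growing? In the autumn run ring rose 18 percentage points between the first two readings but 0.5 points between the last two, close to the scatter of 0.3 points, so I took the last reading as the crossing. There c ring / c substrate read 6.14. This is the crossing ratio X, the value of c ring / c substrate at which ring is used up as fast as it is made. I assumed that X holds at the other temperatures too.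

Second, does east reach X? The substrate constant read 0.00645 min⁻¹ in the dusk run and 0.0384 min⁻¹ in the autumn run. Taken evenly per degree, that gave me 0.0136 min⁻¹ for east and 0.126 min⁻¹ at 0 °C. East should keep 44.3% substrate. With a selectivity of 0.768, read from the first autumn reading, it should hold 42.8% ring. Its ratio of 0.965 stays below X, so east stops while ring is still growing.

Third, how long does a warm flask overstay? Substrate stood at 10.0% at the crossing in the autumn run, and I assumed the same mark for both warm flasks. West should get there after 18.3 min and then spend 41.7 min past the crossing. South-west needs 14.0 min of its warm 20.0 min, so it overstays less. I expected south-west to come out ahead.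

The forecast named the same flask: south-west, with east 43% (39% to 47%), south-west 58% (51% to 66%) and west 38% (25% to 55%), and it said of south-west that “the warm step finishes most of the remaining substrate with little time for decay”.

The flasks gave south-west as the winner: east 43.7%, south-west 64.5%, which is 6.5 points above the forecast, and west 42.5%.

    substrate → ring (k = 0.00190 s⁻¹, Ea = 90.0 kJ mol⁻¹)
    2 substrate ⇌ open dimer (K = 1.80 L mol⁻¹, k = 2.20 × 10⁻⁴ L mol⁻¹ s⁻¹, Ea = 59.0 kJ mol⁻¹, ΔH = −8.00 kJ mol⁻¹)
    ring ⇌ isomer of the product (K = 6.10, k = 2.80 × 10⁻⁴ s⁻¹, Ea = 79.0 kJ mol⁻¹, ΔH = −53.0 kJ mol⁻¹)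
    substrate ⇌ dormant form (K = 8.10, k = 1.10 × 10⁻⁴ s⁻¹, Ea = 92.0 kJ mol⁻¹, ΔH = −10.0 kJ mol⁻¹)
    (constants at 0 °C)

At 1.00 h south-west stood at a ratio of 12.0, twice X. East stood at 0.961, and there ring was made 5.35 times faster than it was used up, each step taken net, against 6.39 reckoned from X. For the east flask repeated at −40 °C, the same reckoning gives a constant of 3.30 × 10⁻⁴ min⁻¹ and a ratio of 0.0154, far below X. That flask held 0.757% ring beside 98.7% substrate, a ratio of 0.00767.

The data are simulated from invented constants; noise was put on by code.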